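**Strategy.** Ring A of this ent-labdane is closed last, onto a finished ring B, by stitching a two-carbon unit (C2–C3) between C1 and C4. The precursor is a trans-fused bicyclic lactol in which C1 (aldehyde level) is tied to the C19 oxygen and C4 carries an exocyclic methylene (C18). Iron-hydride hydrogen-atom transfer gives the tertiary C4 radical, which adds to vinyltriphenylphosphonium bromide; the ylide then olefinates C1 in the same flask. The step exploits the 1,3-diaxial pair C19/C20 on ring A: the temporary C1–O–C19 ring lets the axial C20 methyl on C10 steer attack at C4, so the C4 quaternary centre, ring A and the free C19 alcohol arise together.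

Key step: step 12

Remark on numbering: labdane numbering is used (ring A = C1–C5, C10; ring B = C5–C10; C17 = exocyclic CH2 on C8; C18 = methyl and C19 = CH2O on C4; C20 = methyl on C10; side chain C11–C16).

Assumption: each chiral ligand or alkaloid is specified by the configuration it must deliver (step 2: R at the ring carbon that becomes C5; step 5: the R hemiester); should the named series induce the opposite sense, its pseudo-enantiomer is used.

**Step 1**
Reactants: 1 2-bromoprop-2-en-1-ol
Product: 2 (2-bromoallyloxy)(tert-butyl)dimethylsilane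
Conditions: TBSCl, imidazole, CH2Cl2, 0 °C to rt
Reagents that add atoms: tert-butyldimethylsilyl chloride CC(C)(C)[Si](C)(C)Cl
Why: Standard silyl ether formation on a primary allylic alcohol; no stereocentre is involved.

**Step 2**
Reactants: 2 (2-bromoallyloxy)(tert-butyl)dimethylsilane; 3 2-methylcyclohex-2-en-1-one
Product: 7 (R)-configured trimethylsilyl enol ether of 3-alkenyl-2-methylcyclohexanone, via alkenyllithium 4 (not isolated), via alkenylmagnesium bromide 5 (not isolated), via magnesium enolate 6 (not isolated)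
Conditions: 2, t-BuLi (2 equiv), Et2O, −78 °C; MgBr2·OEt2, −78 °C; then 3, Cu(OTf)2 (5 mol%), chiral hydroxyalkyl-imidazolinium salt (NHC precursor, 6 mol%), Et2O, −78 to −40 °C; TMSCl, Et3N, DMPU, −40 °C to rt
Reagents that add atoms: chlorotrimethylsilane C[Si](C)(C)Cl
Why: Copper/NHC-catalysed asymmetric conjugate addition of a Grignard reagent to an α-substituted cyclic enone with enolate trapping, in which the chiral copper complex selects the enone face and so sets C5 (R), while O-silylation keeps the enolate regiochemistry for the quaternisation of C10.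

**Step 3**
Reactants: 7 silyl enol ether; 8 2-methoxy-1,3-dioxolane
Product: 9 (2S,3R)-2-(1,3-dioxolan-2-yl)-2-methyl-3-alkenylcyclohexanone
Conditions: TMSOTf (10 mol%), CH2Cl2, −78 °C
Reagents that add atoms: none
Why: Mukaiyama-type alkylation of the silyl enol ether by the dioxolan-2-ylium ion, which enters axially and anti to the pseudo-axial C5 alkenyl group, so that the masked formyl group (C1) ends trans to C4 and the C10 methyl cis to it, as the trans ring fusion requires.

**Step 4**
Reactants: 9 keto acetal
Product: 10 (5R,6R)-enol triflate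
Conditions: KHMDS, THF, −78 °C; PhNTf2, −78 to 0 °C
Reagents that add atoms: N-phenylbis(trifluoromethanesulfonimide) O=S(=O)(N(c1ccccc1)S(=O)(=O)C(F)(F)F)C(F)(F)F
Why: The ketone can enolise only toward C8 because C10 is quaternary, so O-triflation of the kinetic enolate gives a single enol triflate.

**Step 5**
Reactants: 11 3-methylglutaric anhydride; 12 benzyl alcohol
Product: 13 (3R)-5-(benzyloxy)-3-methyl-5-oxopentanoic acid
Conditions: quinine (1.1 equiv), BnOH (3 equiv), toluene, −55 °C; 2 N HCl wash
Reagents that add atoms: none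
Why: Cinchona-alkaloid-mediated desymmetrising alcoholysis of a prochiral cyclic anhydride, in which the alkaloid differentiates the enantiotopic carbonyl groups and thereby sets C13.

**Step 6**
Reactants: 13 hemiester
Product: 14 benzyl (3R)-5-hydroxy-3-methylpentanoate
Conditions: BH3·SMe2, THF, −10 °C to rt; MeOH quench
Reagents that add atoms: none
Why: Borane reduces the carboxylic acid chemoselectively in the presence of the ester through the acyloxyborane.

**Step 7**
Reactants: 14 hydroxy ester
Product: 15 benzyl (3S)-5-iodo-3-methylpentanoate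
Conditions: I2, PPh3, imidazole, CH2Cl2, 0 °C
Reagents that add atoms: iodine II
Why: Appel-type iodination of a primary alcohol, which leaves the remote stereocentre untouched (the descriptor changes only through the priority rules).

**Step 8**
Reactants: 15 iodide; 10 enol triflate
Product: 17 trisubstituted C8=C9 alkene carrying the side chain, via alkylzinc iodide 16 (not isolated)
Conditions: 15, Zn dust (1,2-dibromoethane/TMSCl-activated), LiCl, THF, 40 °C; then 10, Pd(OAc)2 (3 mol%), SPhos (6 mol%), THF/NMP, 50 °C
Reagents that add atoms: none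
Why: Negishi sp2–sp3 cross-coupling, in which zinc insertion tolerates the benzyl ester and the primary alkylzinc transmetalates and couples with the hindered enol triflate faster than it undergoes β-hydride elimination.

**Step 9**
Reactants: 17 diene
Product: 18 C8–C9 epoxide (both epoxide faces)
Conditions: mCPBA (1.05 equiv), NaHCO3, CH2Cl2, −20 to 0 °C
Reagents that add atoms: 3-chloroperoxybenzoic acid O=C(OO)c1cccc(Cl)c1
Why: Prilezhaev epoxidation, in which the trisubstituted C8=C9 alkene is far more nucleophilic than the 1,1-disubstituted alkene that bears an allylic oxygen; the epoxide face is of no consequence.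

**Step 10**
Reactants: 18 epoxide
Product: 19 C8 ketone with the side chain on C9
Conditions: BF3·OEt2, CH2Cl2, −78 °C; then DBU (cat.), rt
Reagents that add atoms: none
Why: Meinwald rearrangement, in which Lewis-acid opening at the tertiary C9 and a 1,2-hydride shift from C8 give the C8 ketone (migration of C7 would create two adjacent quaternary carbons), and base equilibrates the α-carbon C9 toward the epimer with the equatorial side chain, a centre that stays under thermodynamic control until step 15.

**Step 11**
Reactants: 19 keto acetal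
Product: 20 trans-fused methylene lactol (anomers)
Conditions: 2 N HCl, THF, 40 °C
Reagents that add atoms: water O
Why: Acid hydrolysis of the silyl ether and the dioxolane, after which the free C19 hydroxyl captures the C1 aldehyde as a six-membered lactol that is trans-fused because C1 and C4 are trans on ring B.

**Step 12**
Reactants: 20 lactol; 21 triphenyl(vinyl)phosphonium bromide
Product: 24 benzyl ent-19-hydroxy-8-oxo-17-norlabd-1-en-15-oate, via phosphonium salt 22 (not isolated), via ylide 23 (not isolated)
Conditions: Fe(acac)3 (30 mol%), PhSiH2(Oi-Pr) (2.5 equiv), 21 (1.5 equiv), THF/i-PrOH, 40 °C; then, same flask, evaporate, THF, KHMDS (2.5 equiv), −78 °C to rt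
Reagents that add atoms: none
Why: Proposed new method: iron-hydride hydrogen-atom transfer to the C4=C18 methylene gives the tertiary C4 radical inside the lactol ring, which adds to the vinylphosphonium salt (C3–C4) and is reduced and protonated to phosphonium salt 22; base then opens the lactol and ylide 23 closes onto the C1 aldehyde (C1=C2). The closest known reaction types are hydrogen-atom-transfer-initiated radical conjugate addition–aldol annulations (radical–polar crossover) and the Michael–Wittig annulation of vinylphosphonium salts (Schweizer reaction). Ring A is closed by an intramolecular Wittig olefination, a 6-exo-trig attack of the ylide carbon C2 on the C1 carbonyl that can give only the cis ring alkene. The one new stereocentre, C4, is set in the radical addition by the axial C20 methyl on C10, which is 1,3-syn-axial to C4 in the chair lactol ring, so the acceptor should enter equatorially and C19 should end axial and cis to C20 once ring A has formed. The step needs hydrogen-atom transfer only at the 1,1-disubstituted alkene and olefination only at C1; no other alkene is present because C8 is still a ketone, and attack on the C8 ketone would require a bridged seven-membered ring.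

**Step 13**
Reactants: 24 hydroxy ketone; 25 (2R)-2-methylbutanoic acid
Product: 26 C19 (2R)-2-methylbutanoate
Conditions: DCC (1.5 equiv), DMAP (0.3 equiv), CH2Cl2, 0 °C to rt
Reagents that add atoms: none
Why: Steglich esterification of the primary neopentyl C19 alcohol, under which the α-stereocentre of the acid is not enolised.

**Step 14**
Reactants: 26 benzyl ester
Product: 27 saturated keto acid
Conditions: H2 (1 atm), 10% Pd/C, EtOAc, rt
Reagents that add atoms: none
Why: Heterogeneous hydrogenation saturates the cis-disubstituted C1=C2 alkene and hydrogenolyses the benzyl ester in one operation, and it forms no stereocentre.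

**Step 15**
Reactants: 27 keto acid
Product: 28 target acid CNP0365997.1
Conditions: Ph3PCH3Br (4 equiv), KOt-Bu (3.8 equiv), THF, 0 to 50 °C; aqueous citric acid work-up
Reagents that add atoms: methyltriphenylphosphonium bromide C[P+](c1ccccc1)(c1ccccc1)c1ccccc1.[Br-]
Why: Wittig methylenation of the C8 ketone with excess ylide (one equivalent is taken up by the carboxylic acid), to which the hindered C19 ester should be inert and under which C9 keeps its thermodynamic configuration.

**Compound list**
1 | 2-bromoprop-2-en-1-ol | C=C(Br)CO | starting material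
2 | [(2-bromoprop-2-en-1-yl)oxy](tert-butyl)dimethylsilane | C=C(Br)CO[Si](C)(C)C(C)(C)C | intermediate
3 | 2-methylcyclohex-2-en-1-one | CC1=CCCCC1=O | starting material
4 | {3-[(tert-butyldimethylsilyl)oxy]prop-1-en-2-yl}lithium | [Li]C(=C)CO[Si](C)(C)C(C)(C)C | intermediate (not isolated)
5 | {3-[(tert-butyldimethylsilyl)oxy]prop-1-en-2-yl}magnesium bromide | Br[Mg]C(=C)CO[Si](C)(C)C(C)(C)C | intermediate (not isolated)
6 | bromomagnesium enolate of (3R)-3-{3-[(tert-butyldimethylsilyl)oxy]prop-1-en-2-yl}-2-methylcyclohexan-1-one | CC1=C(O[Mg]Br)CCC[C@@H]1C(=C)CO[Si](C)(C)C(C)(C)C | intermediate (not isolated)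
7 | tert-butyldimethyl({2-[(1R)-2-methyl-3-(trimethylsilyloxy)cyclohex-2-en-1-yl]prop-2-en-1-yl}oxy)silane | CC1=C(O[Si](C)(C)C)CCC[C@@H]1C(=C)CO[Si](C)(C)C(C)(C)C | intermediate
8 | 2-methoxy-1,3-dioxolane | COC1OCCO1 | starting material
9 | (2S,3R)-3-{3-[(tert-butyldimethylsilyl)oxy]prop-1-en-2-yl}-2-(1,3-dioxolan-2-yl)-2-methylcyclohexan-1-one (dioxolanyl trans to alkenyl) | O=C1CCC[C@H](C(=C)CO[Si](C)(C)C(C)(C)C)[C@@]1(C)C1OCCO1 | intermediate
10 | (5R,6R)-5-{3-[(tert-butyldimethylsilyl)oxy]prop-1-en-2-yl}-6-(1,3-dioxolan-2-yl)-6-methylcyclohex-1-en-1-yl trifluoromethanesulfonate | FC(F)(F)S(=O)(=O)OC1=CCC[C@H](C(=C)CO[Si](C)(C)C(C)(C)C)[C@@]1(C)C1OCCO1 | intermediate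
11 | 3-methylglutaric anhydride (4-methyloxane-2,6-dione) | CC1CC(=O)OC(=O)C1 | starting material
12 | benzyl alcohol | OCc1ccccc1 | starting material
13 | (3R)-5-(benzyloxy)-3-methyl-5-oxopentanoic acid | OC(=O)C[C@@H](C)CC(=O)OCc1ccccc1 | intermediate
14 | benzyl (3R)-5-hydroxy-3-methylpentanoate | OCC[C@@H](C)CC(=O)OCc1ccccc1 | intermediate
15 | benzyl (3S)-5-iodo-3-methylpentanoate | ICC[C@@H](C)CC(=O)OCc1ccccc1 | intermediate
16 | [(3S)-5-(benzyloxy)-3-methyl-5-oxopentyl]zinc iodide | I[Zn]CC[C@@H](C)CC(=O)OCc1ccccc1 | intermediate (not isolated)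
17 | benzyl (3R)-5-[(5R,6R)-5-{3-[(tert-butyldimethylsilyl)oxy]prop-1-en-2-yl}-6-(1,3-dioxolan-2-yl)-6-methylcyclohex-1-en-1-yl]-3-methylpentanoate | O=C(OCc1ccccc1)C[C@H](C)CCC1=CCC[C@H](C(=C)CO[Si](C)(C)C(C)(C)C)[C@@]1(C)C1OCCO1 | intermediate
18 | C8–C9 epoxide of 17 (7-oxabicyclo[4.1.0]heptane; mixture of epoxide faces; C5, C10, C13 as in 17) | O=C(OCc1ccccc1)C[C@H](C)CCC12OC1CC[C@H](C(=C)CO[Si](C)(C)C(C)(C)C)[C@@]2(C)C1OCCO1 | intermediate
19 | benzyl (3R)-5-[(1S,2R,3R)-3-{3-[(tert-butyldimethylsilyl)oxy]prop-1-en-2-yl}-2-(1,3-dioxolan-2-yl)-2-methyl-6-oxocyclohexyl]-3-methylpentanoate | O=C1CC[C@H](C(=C)CO[Si](C)(C)C(C)(C)C)[C@](C2OCCO2)(C)[C@@H]1CC[C@@H](C)CC(=O)OCc1ccccc1 | intermediate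
20 | benzyl (3R)-5-[(4aR,8S,8aR)-1-hydroxy-8a-methyl-4-methylidene-7-oxooctahydro-1H-isochromen-8-yl]-3-methylpentanoate (lactol, both anomers) | O=C1CC[C@@H]2C(=C)COC(O)[C@@]2(C)[C@@H]1CC[C@@H](C)CC(=O)OCc1ccccc1 | intermediate
21 | triphenyl(vinyl)phosphonium bromide | C=C[P+](c1ccccc1)(c1ccccc1)c1ccccc1.[Br-] | starting material
22 | {2-[(4R,4aR,8S,8aR)-8-[(3R)-5-(benzyloxy)-3-methyl-5-oxopentyl]-1-hydroxy-4,8a-dimethyl-7-oxooctahydro-1H-isochromen-4-yl]ethyl}triphenylphosphonium bromide | O=C1CC[C@@H]2[C@@](C)(CC[P+](c3ccccc3)(c3ccccc3)c3ccccc3)COC(O)[C@@]2(C)[C@@H]1CC[C@@H](C)CC(=O)OCc1ccccc1.[Br-] | intermediate (not isolated)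
23 | ring-opened ylide: benzyl (3R)-5-[(1S,2R,3R)-2-formyl-3-[(2R)-1-hydroxy-2-methyl-4-(triphenyl-λ5-phosphanylidene)butan-2-yl]-2-methyl-6-oxocyclohexyl]-3-methylpentanoate | O=C1CC[C@H]([C@](C)(CO)CC=P(c2ccccc2)(c2ccccc2)c2ccccc2)[C@](C=O)(C)[C@@H]1CC[C@@H](C)CC(=O)OCc1ccccc1 | intermediate (not isolated)
24 | benzyl (3R)-5-[(1S,4aS,5R,8aR)-5-(hydroxymethyl)-5,8a-dimethyl-2-oxo-1,2,3,4,4a,5,6,8a-octahydronaphthalen-1-yl]-3-methylpentanoate | O=C1CC[C@@H]2[C@](C)(CO)CC=C[C@@]2(C)[C@@H]1CC[C@@H](C)CC(=O)OCc1ccccc1 | intermediate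
25 | (2R)-2-methylbutanoic acid | CC[C@@H](C)C(=O)O | starting material
26 | benzyl (3R)-5-[(1S,4aS,5R,8aR)-5,8a-dimethyl-5-({[(2R)-2-methylbutanoyl]oxy}methyl)-2-oxo-1,2,3,4,4a,5,6,8a-octahydronaphthalen-1-yl]-3-methylpentanoate | O=C1CC[C@@H]2[C@](C)(COC(=O)[C@H](C)CC)CC=C[C@@]2(C)[C@@H]1CC[C@@H](C)CC(=O)OCc1ccccc1 | intermediate
27 | (3R)-5-[(1S,4aS,5R,8aR)-5,8a-dimethyl-5-({[(2R)-2-methylbutanoyl]oxy}methyl)-2-oxodecahydronaphthalen-1-yl]-3-methylpentanoic acid | O=C1CC[C@@H]2[C@](C)(COC(=O)[C@H](C)CC)CCC[C@@]2(C)[C@@H]1CC[C@@H](C)CC(=O)O | intermediate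
28 | (3R)-5-[(1R,4aS,5R,8aS)-5,8a-dimethyl-2-methylidene-5-({[(2R)-2-methylbutanoyl]oxy}methyl)decahydronaphthalen-1-yl]-3-methylpentanoic acid (ent-19-[(2R)-2-methylbutanoyloxy]labd-8(17)-en-15-oic acid, 13R) | C=C1CC[C@@H]2[C@](C)(COC(=O)[C@H](C)CC)CCC[C@@]2(C)[C@@H]1CC[C@@H](C)CC(=O)O | target

**Totals.** Total step count: 15. Longest linear sequence: 12 steps (steps 1–4 and 8–15); steps 5–7 make the side-chain iodide.

**Steps most likely to fail**

1. Step 12 (proposed new method). The radical–polar crossover may stop short: the C4 radical may simply be reduced, the vinylphosphonium salt may be consumed by the iron hydride, or the ylide may be quenched before it olefinates, and the facial selectivity at C4 may be lower than the chair model suggests. Fallback with known chemistry: it sets out from lactol 20. An iron-hydride reductive olefin coupling (Fe(acac)3, PhSiH3, EtOH/THF) with 1-phenyl-5-(vinylsulfonyl)-1H-tetrazole, a Giese addition to a vinyl sulfone, should give the tetrazolyl sulfone lactol F1 with the same control at C4. Treatment of F1 with KHMDS in THF should then effect an intramolecular Julia–Kocienski olefination on the lactol-derived aldehyde, and the route is rejoined at 24.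

2. Step 2. Alkenyl transfer to the α-methyl enone may be slow and poorly enantioselective. Fallback: it sets out from bromide 2, converted to Grignard reagent 5 as before, and uses cyclohex-2-en-1-one, the best-precedented acceptor. Copper/phosphoramidite-catalysed conjugate addition with TMSCl trapping should give silyl enol ether F2. Regiospecific enolate release and methylation (MeLi, then MeI) should give 2-methyl ketone F3. Thermodynamic silylation (TMSCl, NaI, Et3N, MeCN) should then give the tetrasubstituted enol ether, and the route is rejoined at 7.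

3. Step 10. The cationic rearrangement may take other paths, namely ring contraction by migration of C7, or ionisation of the dioxolane or of the allylic silyl ether by the Lewis acid. Fallback: it sets out from epoxide 18. Titanium(III)-mediated reductive epoxide opening (Cp2TiCl2, Zn, 1,4-cyclohexadiene, THF; Nugent–RajanBabu reagent) proceeds through the tertiary C9 radical and should give the secondary C8 alcohol F4. Dess–Martin oxidation and equilibration with DBU rejoin the route at 19.

**Further compounds**
F1 | step 12 | benzyl (3R)-5-[(4R,4aR,8S,8aR)-1-hydroxy-4,8a-dimethyl-7-oxo-4-{2-[(1-phenyl-1H-tetrazol-5-yl)sulfonyl]ethyl}octahydro-1H-isochromen-8-yl]-3-methylpentanoate | O=C1CC[C@@H]2[C@@](C)(CCS(=O)(=O)c3nnnn3-c3ccccc3)COC(O)[C@@]2(C)[C@@H]1CC[C@@H](C)CC(=O)OCc1ccccc1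
F2 | step 2 | tert-butyldimethyl({2-[(1S)-3-(trimethylsilyloxy)cyclohex-2-en-1-yl]prop-2-en-1-yl}oxy)silane | C[Si](C)(C)OC1=C[C@@H](C(=C)CO[Si](C)(C)C(C)(C)C)CCC1
F3 | step 2 | (3S)-3-{3-[(tert-butyldimethylsilyl)oxy]prop-1-en-2-yl}-2-methylcyclohexan-1-one (C2 epimers, mainly trans) | O=C1CCC[C@H](C(=C)CO[Si](C)(C)C(C)(C)C)C1C
F4 | step 10 | benzyl (3R)-5-[(2R,3R)-3-{3-[(tert-butyldimethylsilyl)oxy]prop-1-en-2-yl}-2-(1,3-dioxolan-2-yl)-6-hydroxy-2-methylcyclohexyl]-3-methylpentanoate (C8 and C9 epimers) | OC1CC[C@H](C(=C)CO[Si](C)(C)C(C)(C)C)[C@](C2OCCO2)(C)C1CC[C@@H](C)CC(=O)OCc1ccccc1
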